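(The readings were computed from invented constants; the scatter is artificial.)

I am deciding how to charge the next flask, and the easy step is the end of the north run. From 3.00 h on, links read 0% and over-reaction product holds at 0.0735 M, out of 0.18 M of second end groups.

| flask | first end groups | second end groups | remark | time |
|---|---|---|---|---|
| north | 0.20 M | 0.18 M | run made earlier |  |
| north-east | 0.20 M | 0.090 M | run made earlier |  |
| north-west | 0.20 M | 0.14 M | run made earlier |  |
| zeta | 0.20 M (fed, over 5.0 h) | 0.180 M | all else is in the flask from the start; the feed brings no volume worth counting | 6.0 h |
| eta | 0.20 M (fed, over 80 min) | 0.180 M | all else is in the flask from the start; the feed brings no volume worth counting | 6.0 h |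
| epsilon | 0.20 M | 0.180 M (fed, over 5.0 h) | all else is in the flask from the start; the feed brings no volume worth counting | 6.0 h |
| delta | 0.20 M | 0.180 M | everything together at the start | 6.0 h |

- north (time / h: over-reaction product / %, links / %): 0.833: 34, 4; 1.50: 35, 3; 2.50: 38, 1; 3.00: 37, 0; 4.00: 36, 0; 5.00: 37, 0; 6.00: 37, 0
- north-east (time / h: over-reaction product / %, links / %): 0.333: 8, 6; 1.00: 14, 2; 1.50: 11, 3; 2.50: 15, 0; 4.00: 10, 0; 5.00: 14, 0; 6.00: 9, 0
- north-west (time / h: over-reaction product / %, links / %): 0.333: 16, 11; 1.00: 24, 0; 1.50: 23, 0; 2.50: 21, 1; 4.00: 20, 3; 5.00: 23, 0; 6.00: 29, 2

(scatter of a reading: 2 percentage points)

- the flask with the highest amount of over-reaction product, in percent of the first end groups charged ("all alike" if they lie within 1.5 percentage points) (zeta / eta / epsilon / delta / all alike)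
- final over-reaction product, as a percentage of the first end groups charged, in zeta
- final over-reaction product, as a percentage of the first end groups charged, in eta
- final over-reaction product, as a percentage of the first end groups charged, in epsilon
- final over-reaction product, as a percentage of the first end groups charged, in delta

- the numbers in the tables scatter with a standard deviation of 2 percentage points

I count one second end group per link, so 0.106 M went to something unseen. The yield on second end groups is 40.8% in north and 26.7% in north-east, so it rises with the charge. I therefore take the link step as first order in second end groups and a rival as indifferent to their level. At level B the links then get the share B/(B + K), with B/K as the selectivity factor. Summed while a charge B is used up with first end groups outlasting it, this gives O = B − K ln(1 + B/K), where O is the final product in M.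

K appears on both sides, so I iterate. Setting the logarithm to 1 gives 0.106 M, putting that back gives 0.108 M, and one more round gives 0.108 M. This is K, the level of second end groups at which links and the rival take equal shares. The rule then gives 12.2% for north-east, where the plateau reads 12.0%, and 25.1% for north-west, where it reads 23.2%.

The rule holds no dosing time, so delta, zeta and eta all reckon at 37.0%. But zeta takes its first end groups by a feed over 5.0 h, a dosing no run tests, so I charge everything together. In north-east, links plus product match the plateau by 0.333 h, so its charge went at 0.270 M h⁻¹ or faster, against 0.0360 M h⁻¹ fed in epsilon. The level there stays low, and I expect a low yield.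

The forecast, which differs from me on the feeds, names zeta as highest, with zeta 40%, eta 39%, epsilon 12% and delta 37%, holding that “Feeding first end groups slowly keeps second end groups abundant”.

    first end groups + second end groups → links (k = 0.0276 M⁻¹ s⁻¹)
    first end groups + second end groups → rings, rate k2*[first end groups] as long as [second end groups] is above zero (k = 0.00285 s⁻¹)
    second end groups → decomposed reagent (k = 5.41 × 10⁻⁴ s⁻¹)
    links → over-reaction product (k = 8.61 × 10⁻⁴ s⁻¹)

Delta ends highest at 35.3%, against 6.47% in zeta, 15.0% in eta and 0.0164% in epsilon. My equal figure for the feeds fails: at 6.00 h zeta holds 0.136 M of decomposed reagent, and delta 0.0117 M. The neighbouring flask is delta with 0.80 M of first end groups, charged together. The same K gives the same product in M, so 9.24% of this larger charge. The neighbour ends at 9.35%, with 77.8% of its first end groups left.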